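Retrosynthetic cuts, in order: the two O-CH3 bonds on O5 and O7; the C2-C1' bond between ring B (the 4-pyranone ring) and the tridecyl chain, which leads back to 5,7-dimethoxy-6,8-dimethylchromone and tridecanal; O1-C2 and C2-C3 of ring B (C2 comes from DMF-DMA); the C4a-C4 aryl-acetyl bond; one aryl-CH3 bond.
Forward: ring A (the benzene ring) is bought as 2,4,6-trimethoxytoluene and filled to full substitution by lithiation/methylation and Friedel-Crafts acetylation. Ring B is then closed on it through an enaminone, the C13 chain is joined to the finished bicycle, and the two phenols are freed last.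
Enabling feature: the vinylogous ester O1-C2(H)=C3-C4=O of ring B. Silylation of the C4 oxygen makes ring B an aromatic benzopyrylium cation that binds a phosphine at C2. Loss of the C2 hydrogen then gives a C2 ylide, so the natural acceptor C2 becomes a donor and can be joined to the acceptor carbon of an aldehyde (Wittig).
The olefin so formed is the anhydrobase of a 2-alkylbenzopyrylium ion, and protonation at C1' with loss of silicon gives back the pyranone. C2-H thus becomes C2-CH2R with no halide at C2, no transition metal and no re-oxidation, and since C5 to C8 of ring A are all substituted, no other ring position can interfere.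
Stereochemistry: the target has no stereocentre and no stereogenic double bond; the C2 centre and the E/Z alkene of the intermediates are transient and are erased in the same flask.

Key step: step 4

Assumption: 1, 8 and all reagents are taken as commercial. Atoms are numbered as in chromone (O1, C2, C3, C4, C4a, C5 to C8, C8a), and C1' is the chain carbon bound to C2.

Step 1
Reactants: 1 2,4,6-trimethoxytoluene
Product: 3 1,3,5-trimethoxy-2,4-dimethylbenzene, via aryllithium 2 (not isolated)
Conditions: n-BuLi, TMEDA, THF, 0 °C to rt; MeI, -78 °C to rt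
Reagents that add atoms: iodomethane, CI
Why: Directed ortho-metalation, in which each of the two equivalent ring hydrogens of 1 lies between two methoxy groups, so that n-BuLi should lithiate there rather than at the benzylic methyl group and the aryllithium is then methylated by SN2 attack on MeI.

Step 2
Reactants: 3 1,3,5-trimethoxy-2,4-dimethylbenzene
Product: 5 1-(2-hydroxy-4,6-dimethoxy-3,5-dimethylphenyl)ethanone, via trimethoxy ketone 4 (not isolated)
Conditions: AcCl (1.2 equiv), AlCl3 (2.5 equiv), CH2Cl2, 0 °C to rt; ice-water
Reagents that add atoms: acetyl chloride, CC(=O)Cl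
Why: Friedel-Crafts acylation at the only free position of a very electron-rich arene, followed in the same flask by chelation-directed AlCl3 cleavage of one of the two equivalent O-methyl groups ortho to the new carbonyl group, which should stop there because the aluminium chelate is deactivated.

Step 3
Reactants: 5 1-(2-hydroxy-4,6-dimethoxy-3,5-dimethylphenyl)ethanone
Product: 7 5,7-dimethoxy-6,8-dimethyl-4H-chromen-4-one, via enaminone 6 (not isolated)
Conditions: DMF-DMA, toluene, 100 °C; concentrate; conc. HCl, CH2Cl2, 40 °C
Reagents that add atoms: N,N-dimethylformamide dimethyl acetal, COC(OC)N(C)C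
Why: Condensation of the acetyl CH3 group with DMF-DMA gives the enaminone, and acid then triggers 6-endo-trig oxa-Michael attack of the ortho phenol and loss of dimethylamine (the enaminone route to 2,3-unsubstituted chromones), only one phenol being available for the closure.

Step 4
Reactants: 7 5,7-dimethoxy-6,8-dimethyl-4H-chromen-4-one, 8 tridecanal
Product: 13 5,7-dimethoxy-6,8-dimethyl-2-tridecyl-4H-chromen-4-one, via benzopyrylium triflate 9 (not isolated), via phosphonium triflate 10 (not isolated), via ylide 11 (not isolated), via tridecylidene chromene 12 (not isolated)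
Conditions: TBSOTf (1.2 equiv), THF, 0 °C to rt; PBu3 (1.2 equiv), -78 to 0 °C; n-BuLi (1.2 equiv), -78 °C; 8 (1.3 equiv), -78 °C to rt; 1 M aq HCl, rt
Reagents that add atoms: none
Why: Proposed new method: O-silylation of the C4 carbonyl oxygen by TBSOTf turns ring B into the aromatic cation 9, PBu3 adds to its only unsubstituted electrophilic carbon C2 to give 10, n-BuLi removes the C2 hydrogen (alpha to phosphorus and to O1, allylic to C3=C4) to give ylide 11, and 11 attacks the carbonyl carbon of 8 and collapses through an oxaphosphetane to Bu3P=O and 12, so that two carbons that are both natural acceptors are joined by polarity reversal at C2. Compound 12 is the anhydrobase of a 2-alkylbenzopyrylium ion, so aqueous acid should protonate the exocyclic carbon C1', regain the aromatic cation and then pass silicon to water, which gives the chromone oxidation level without an oxidant and takes out both helpers in the same flask. The closest known reaction types are the phosphoniosilylation and Wittig beta-functionalisation of cyclic enones and the Wittig olefination of pyranylphosphonium salts made from pyrylium salts and PBu3, but the sequence has no direct precedent on a chromone. No ring is closed and no stereocentre is kept: C2 of 10 is formed racemic and is flattened in 11, and both alkene isomers of 12 converge on 13. The step needs attack of the phosphine at C2 and not at C4, and reaction of the allylic ylide at its alpha carbon C2 and not at its gamma carbon C4; both follow from the silyloxy group and ring A on C4, while the full substitution of ring A (C5 to C8) leaves n-BuLi no ring hydrogen to remove. PBu3 is preferred to PPh3 because the cation, stabilised by three oxygen donors, is a weak carbon Lewis acid and must be held fully as 10 before the base is added.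

Step 5
Reactants: 13 5,7-dimethoxy-6,8-dimethyl-2-tridecyl-4H-chromen-4-one
Product: 14 5,7-dihydroxy-6,8-dimethyl-2-tridecyl-4H-chromen-4-one (target)
Conditions: BBr3 (5 equiv), CH2Cl2, -78 °C to rt; ice-water
Reagents that add atoms: none
Why: Lewis-acid ether cleavage with BBr3, in which the 5-O-methyl group leaves with the help of chelation to the C4 carbonyl and the 7-O-methyl group, twisted out of conjugation by its two ortho methyl groups, stays basic enough to bind boron, while an acid-induced opening and reclosure of ring B (Wessely-Moser type) would be degenerate because ring A is symmetric.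

Compound list
1 | 2,4,6-trimethoxytoluene | Cc1c(OC)cc(OC)cc1OC | starting material
2 | (2,4,6-trimethoxy-3-methylphenyl)lithium | [Li]c1c(OC)cc(OC)c(C)c1OC | intermediate
3 | 1,3,5-trimethoxy-2,4-dimethylbenzene | COc1cc(OC)c(C)c(OC)c1C | intermediate
4 | 1-(2,4,6-trimethoxy-3,5-dimethylphenyl)ethanone | CC(=O)c1c(OC)c(C)c(OC)c(C)c1OC | intermediate
5 | 1-(2-hydroxy-4,6-dimethoxy-3,5-dimethylphenyl)ethanone | CC(=O)c1c(O)c(C)c(OC)c(C)c1OC | intermediate
6 | (E)-3-(dimethylamino)-1-(2-hydroxy-4,6-dimethoxy-3,5-dimethylphenyl)prop-2-en-1-one | CN(C)/C=C/C(=O)c1c(O)c(C)c(OC)c(C)c1OC | intermediate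
7 | 5,7-dimethoxy-6,8-dimethyl-4H-chromen-4-one | O=c1ccoc2c(C)c(OC)c(C)c(OC)c12 | intermediate
8 | tridecanal | CCCCCCCCCCCCC=O | starting material
9 | 4-(tert-butyldimethylsilyloxy)-5,7-dimethoxy-6,8-dimethylchromenylium trifluoromethanesulfonate | CC(C)(C)[Si](C)(C)Oc1cc[o+]c2c(C)c(OC)c(C)c(OC)c12.[O-]S(=O)(=O)C(F)(F)F | intermediate
10 | tributyl[4-(tert-butyldimethylsilyloxy)-5,7-dimethoxy-6,8-dimethyl-2H-chromen-2-yl]phosphonium trifluoromethanesulfonate (racemic at C2) | CCCC[P+](CCCC)(CCCC)C1C=C(O[Si](C)(C)C(C)(C)C)c2c(OC)c(C)c(OC)c(C)c2O1.[O-]S(=O)(=O)C(F)(F)F | intermediate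
11 | tributyl[4-(tert-butyldimethylsilyloxy)-5,7-dimethoxy-6,8-dimethyl-2H-chromen-2-ylidene]phosphorane | CCCCP(CCCC)(CCCC)=C1C=C(O[Si](C)(C)C(C)(C)C)c2c(OC)c(C)c(OC)c(C)c2O1 | intermediate
12 | tert-butyl[(5,7-dimethoxy-6,8-dimethyl-2-tridecylidene-2H-chromen-4-yl)oxy]dimethylsilane (E/Z mixture) | CCCCCCCCCCCCC=C1C=C(O[Si](C)(C)C(C)(C)C)c2c(OC)c(C)c(OC)c(C)c2O1 | intermediate
13 | 5,7-dimethoxy-6,8-dimethyl-2-tridecyl-4H-chromen-4-one | CCCCCCCCCCCCCc1cc(=O)c2c(OC)c(C)c(OC)c(C)c2o1 | intermediate
14 | 5,7-dihydroxy-6,8-dimethyl-2-tridecyl-4H-chromen-4-one | CCCCCCCCCCCCCc1cc(=O)c2c(O)c(C)c(O)c(C)c2o1 | target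

Total step count: 5. Longest linear sequence: 5 steps (1 to 14); 8 is bought and enters at step 4.

Steps most likely to fail

Step 4 (the labelled step). Three processes may go wrong:
- The phosphine may capture the donor-stabilised cation incompletely, so that n-BuLi adds to C2 itself.
- Deprotonation may occur at a butyl group on phosphorus in place of C2.
- The enolisable aldehyde may transfer a proton to the basic ylide.

The fallback uses known chemistry with normal polarity and a later re-oxidation. It sets out from 7 and comes back at 13. 1-Bromotridecane and Mg in THF give tridecylmagnesium bromide F1. Its CuBr·SMe2-catalysed, TMSCl-accelerated conjugate addition to 7 (THF, -78 °C) gives 5,7-dimethoxy-6,8-dimethyl-2-tridecyl-4-(trimethylsilyloxy)-2H-chromene F2. Saegusa-Ito oxidation of this silyl enol ether with Pd(OAc)2 in MeCN restores the C2=C3 double bond and gives 13.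

Step 2. More than one O-methyl group may be lost (the second ortho ether or the hindered para ether), or the cleavage may stay incomplete, so that mixtures of phenols arise. The fallback sets out from 3 and comes back at 5. The acyl group is brought in by an anionic route and the ether cleavage becomes a separate, chelation-controlled operation. n-BuLi/TMEDA lithiates the last ring C-H of 3 to (2,4,6-trimethoxy-3,5-dimethylphenyl)lithium F3. N-methoxy-N-methylacetamide acylates it to 4 (aq NH4Cl quench), which is now isolated. BCl3 (1.1 equiv, CH2Cl2, -78 to 0 °C) then removes one of the two equivalent ortho O-methyl groups through a six-membered boron chelate to give 5.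

Step 5. The reaction may stall after the fast, chelation-assisted cleavage at O5, so that the 7-O-methyl ether stays on a waxy long-chain product that is hard to purify. The fallback sets out from 7 and comes back at 14. The protecting groups are exchanged before the coupling, so that the forcing ether cleavage falls on a small early intermediate and the last step becomes a hydrogenolysis.
- 48% aq HBr in AcOH at reflux cleaves both ethers of 7 to 5,7-dihydroxy-6,8-dimethyl-4H-chromen-4-one F4.
- BnBr and K2CO3 in DMF give 5,7-bis(benzyloxy)-6,8-dimethyl-4H-chromen-4-one F5.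
- The sequence of step 4 then runs through the benzopyrylium triflate F6, the phosphonium triflate F7, the ylide F8 and the tridecylidene chromene F9 to 5,7-bis(benzyloxy)-6,8-dimethyl-2-tridecyl-4H-chromen-4-one F10.
- Hydrogenolysis (H2, Pd/C, EtOAc, rt) frees both phenols and gives 14.

Further compounds
F1 | step 4 | tridecylmagnesium bromide | CCCCCCCCCCCCC[Mg]Br
F2 | step 4 | 5,7-dimethoxy-6,8-dimethyl-2-tridecyl-4-(trimethylsilyloxy)-2H-chromene (racemic) | CCCCCCCCCCCCCC1C=C(O[Si](C)(C)C)c2c(OC)c(C)c(OC)c(C)c2O1
F3 | step 2 | (2,4,6-trimethoxy-3,5-dimethylphenyl)lithium | [Li]c1c(OC)c(C)c(OC)c(C)c1OC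
F4 | step 5 | 5,7-dihydroxy-6,8-dimethyl-4H-chromen-4-one | O=c1ccoc2c(C)c(O)c(C)c(O)c12
F5 | step 5 | 5,7-bis(benzyloxy)-6,8-dimethyl-4H-chromen-4-one | O=c1ccoc2c(C)c(OCc3ccccc3)c(C)c(OCc3ccccc3)c12
F6 | step 5 | 5,7-bis(benzyloxy)-4-(tert-butyldimethylsilyloxy)-6,8-dimethylchromenylium trifluoromethanesulfonate | CC(C)(C)[Si](C)(C)Oc1cc[o+]c2c(C)c(OCc3ccccc3)c(C)c(OCc3ccccc3)c12.[O-]S(=O)(=O)C(F)(F)F
F7 | step 5 | [5,7-bis(benzyloxy)-4-(tert-butyldimethylsilyloxy)-6,8-dimethyl-2H-chromen-2-yl]tributylphosphonium trifluoromethanesulfonate (racemic at C2) | CCCC[P+](CCCC)(CCCC)C1C=C(O[Si](C)(C)C(C)(C)C)c2c(OCc3ccccc3)c(C)c(OCc3ccccc3)c(C)c2O1.[O-]S(=O)(=O)C(F)(F)F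
F8 | step 5 | [5,7-bis(benzyloxy)-4-(tert-butyldimethylsilyloxy)-6,8-dimethyl-2H-chromen-2-ylidene]tributylphosphorane | CCCCP(CCCC)(CCCC)=C1C=C(O[Si](C)(C)C(C)(C)C)c2c(OCc3ccccc3)c(C)c(OCc3ccccc3)c(C)c2O1
F9 | step 5 | {[5,7-bis(benzyloxy)-6,8-dimethyl-2-tridecylidene-2H-chromen-4-yl]oxy}(tert-butyl)dimethylsilane (E/Z mixture) | CCCCCCCCCCCCC=C1C=C(O[Si](C)(C)C(C)(C)C)c2c(OCc3ccccc3)c(C)c(OCc3ccccc3)c(C)c2O1
F10 | step 5 | 5,7-bis(benzyloxy)-6,8-dimethyl-2-tridecyl-4H-chromen-4-one | CCCCCCCCCCCCCc1cc(=O)c2c(OCc3ccccc3)c(C)c(OCc3ccccc3)c(C)c2o1
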